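**Assumption:** the target has no sp3 stereocentres, so "single enantiomer" is moot. The only stereochemical element is the Z-configured exocyclic trisubstituted alkene, in which the aryl group is cis to the ring oxygen. I checked this against the SMILES as `Ar/C=C2\O…`.

## Retrosynthetic overview
- Target **1** (4-aryl-5-arylidene butenolide) comes from deprotection of MOM ether **2**. **2** comes from an aldol condensation of 4-aryl-2(5H)-furanone **3** with aldehyde **4**, with Z-selective dehydration.
- **3** comes from a Suzuki coupling of 4-bromo-2(5H)-furanone **5** with boronic acid **6**. **5** comes from tetronic acid **7** and oxalyl bromide **8**.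
- Only one ring exists, the butenolide, and it is already present in **7**. The order of bond formation is C4–Ar (Suzuki), then the C5=CH–Ar alkene (condensation), then the phenol is unmasked.

## Route

**Step 1**
Reactants: **7** tetronic acid (4-hydroxyfuran-2(5H)-one); **8** oxalyl bromide
Product: **5** 4-bromofuran-2(5H)-one
Conditions: (COBr)2, DMF (cat.), CH2Cl2, 0 °C → rt
Reagents that add atoms: oxalyl bromide, `O=C(Br)C(=O)Br` (supplies Br)
Why: DMF and oxalyl bromide form a Vilsmeier-type bromoiminium that converts the vinylogous-acid OH into a vinyl bromide by addition–elimination (deoxybromination).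

**Step 2**
Reactants: **5** 4-bromofuran-2(5H)-one; **6** 4-(methoxymethoxy)phenylboronic acid
Product: **3** 4-[4-(methoxymethoxy)phenyl]furan-2(5H)-one
Conditions: Pd(PPh3)4 (5 mol%), KF, THF/H2O (10:1), 60 °C
Reagents that add atoms: none
Why: Suzuki–Miyaura coupling occurs at the electron-poor vinyl C–Br bond. Mild fluoride activation spares the base-sensitive butenolide, and the MOM group survives the conditions. No stereocentre is formed.

**Step 3**
Reactants: **3** 4-[4-(methoxymethoxy)phenyl]furan-2(5H)-one; **4** 3-bromo-4-methoxybenzaldehyde
Product: **2** (Z)-5-(3-bromo-4-methoxybenzylidene)-4-[4-(methoxymethoxy)phenyl]furan-2(5H)-one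
Conditions: **4** (1.2 equiv), DBU (1.2 equiv), MeCN, 0 °C → rt; then Ac2O (2 equiv); then DBU (2 equiv), 50 °C, one pot, protected from light
Reagents that add atoms: none (the aldehyde is a reactant, and the acetate is lost on elimination)
Why: DBU forms the γ-dienolate of **3**, which adds to the aldehyde (vinylogous aldol). Acetylation and DBU-mediated E1cB elimination then give the arylidene butenolide. The transient carbinol and C5 stereocentres are destroyed on elimination. The Z alkene forms under thermodynamic control because the aryl group sits syn to the ring oxygen, away from the C4-aryl group.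

**Step 4**
Reactant: **2**
Product: **1** target
Conditions: TFA, CH2Cl2, 0 °C → rt
Reagents that add atoms: none
Why: Acidolysis of the aryl MOM acetal releases the free phenol. The aryl methyl ether, aryl bromide, enol lactone and Z-alkene are retained under these anhydrous, mild conditions.

## Compound list
1 | (Z)-5-(3-bromo-4-methoxybenzylidene)-4-(4-hydroxyphenyl)furan-2(5H)-one | `COc1ccc(/C=C2\OC(=O)C=C2c2ccc(O)cc2)cc1Br` | target
2 | MOM-protected **1** | `COCOc1ccc(cc1)C1=CC(=O)O/C1=C\c1ccc(OC)c(Br)c1` | intermediate
3 | 4-[4-(methoxymethoxy)phenyl]furan-2(5H)-one | `COCOc1ccc(cc1)C1=CC(=O)OC1` | intermediate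
4 | 3-bromo-4-methoxybenzaldehyde | `COc1ccc(C=O)cc1Br` | starting material
5 | 4-bromofuran-2(5H)-one | `BrC1=CC(=O)OC1` | intermediate (also sold commercially)
6 | 4-(methoxymethoxy)phenylboronic acid | `COCOc1ccc(B(O)O)cc1` | starting material
7 | tetronic acid (4-hydroxyfuran-2(5H)-one) | `OC1=CC(=O)OC1` | starting material
8 | oxalyl bromide | `O=C(Br)C(=O)Br` | starting material (reagent)

## Totals
Total steps: 4. Longest linear sequence: 4 (tetronic acid → **5** → **3** → **2** → **1**).

## Three steps most likely to fail
1. **Step 3 (condensation and Z-selective dehydration).** Risks are an E/Z mixture, incomplete elimination, and side reactions of the dienolate.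
   - Fallback: convert **3** to its 2-silyloxyfuran (TBSOTf, Et3N), do a BF3-mediated Mukaiyama vinylogous aldol with **4**, then dehydrate (MsCl/Et3N, then DBU).
   - A more different route is to build the (Z)-enynoic acid HO2C–CH=C(Ar)–C≡C–Ar′ and close it by Ag- or Pd-catalysed 5-exo-dig cycloisomerisation.
2. **Step 2 (Suzuki on the base-sensitive bromobutenolide).** Risks are protodebromination and ring-opening.
   - Fallback: switch the coupling partner to the 4-tosyloxy- or 4-triflyloxy-furanone made from tetronic acid, or use Stille coupling with 4-(MOMO)phenyl-SnBu3 under base-free conditions.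
3. **Step 4 (MOM removal).** Risks are acid-induced lactone opening and Z→E isomerisation.
   - Fallback: use 4-benzyloxyphenylboronic acid in step 2 and remove the benzyl group at the end with BCl3/pentamethylbenzene at −78 °C, which leaves the methyl ether, aryl bromide and alkene untouched.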